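**Retrosynthetic overview**

1. Kazinol D is traced back to aryl ketone 23 by removal of two MOM ethers and one acetate and by reduction of the C6 acyl carbonyl (the chain carbon attached to ring B) to CH2.
2. The plan rests on ring B, the benzene ring of the chroman (C4a, C5, C6, C7, C8, C8a). Five of its six positions are substituted: oxygen on the neighbours C8 (OH) and C8a (O1 of the pyran ring), carbon on the neighbours C5 (prenyl) and C6 (three-carbon link to ring A). It is cut at C4a–C5 and C6–C7 into diene 8 (C7=C8–C8a=C4a, with the pyran ring and both oxygens in place) and ynone 21 (C5≡C6).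
3. Ynone 21 comes from Weinreb amide 20 and the lithium acetylide of enyne 11. The 1,1-dimethylallyl group of ring A comes from an aromatic Claisen rearrangement of a 4-O-prenyl ether of 2,4-dihydroxybenzaldehyde.
4. Diene 8 comes from lactone 3 (from ethyl 5-oxohexanoate) by ketene acetal phosphate formation, Stille coupling with a 1-ethoxyvinyl stannane, hydrolysis and kinetic enol acetylation.
5. Ring order: the pyran ring first (step 1, as the lactone), ring A bought as an arene, ring B last (step 14).

Key step: step 14

Remark on the chemistry: the target has no stereocentre and no E/Z-defined alkene, so no stereocontrol is needed; the one transient stereocentre (C4a of adduct 22) forms racemic and is erased on aromatisation.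

**Route**

Step 1
Reactants: 1 ethyl 5-oxohexanoate
Product: 3 6,6-dimethyltetrahydro-2H-pyran-2-one, via hydroxy ester alkoxide 2 (not isolated)
Conditions: MeMgBr (1.0 equiv), THF, −78 → −20 °C; aq. NH4Cl; then TsOH·H2O (cat.), CH2Cl2, rt
Reagents that add atoms: methylmagnesium bromide, C[Mg]Br
Why: Grignard addition is much faster at the ketone than at the ester at low temperature, and the tertiary alkoxide 2 closes the six-membered lactone by intramolecular transesterification, which a trace of acid completes (chemoselective 1,2-addition then lactonisation).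

Step 2
Reactants: 3 6,6-dimethyltetrahydro-2H-pyran-2-one
Product: 4 6,6-dimethyl-5,6-dihydro-4H-pyran-2-yl diphenyl phosphate
Conditions: KN(SiMe3)2, (PhO)2P(O)Cl, HMPA, THF, −78 °C
Reagents that add atoms: diphenyl chlorophosphate, O=P(Cl)(Oc1ccccc1)Oc1ccccc1
Why: Enolisation of the lactone and O-phosphorylation of the potassium enolate should give the ketene acetal phosphate, the usual lactone-derived electrophile for palladium-catalysed coupling.

Step 3
Reactants: 4 6,6-dimethyl-5,6-dihydro-4H-pyran-2-yl diphenyl phosphate; 5 tributyl(1-ethoxyvinyl)stannane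
Product: 7 1-(6,6-dimethyl-5,6-dihydro-4H-pyran-2-yl)ethan-1-one, via ethoxyvinyl diene 6 (not isolated)
Conditions: Pd(PPh3)4 (5 mol %), LiCl, THF, 65 °C; then 1 M HCl, THF, 0 °C (short contact)
Reagents that add atoms: water, O
Why: Stille coupling of the ketene acetal phosphate (oxidative addition to zerovalent palladium, chloride-assisted transmetalation, reductive elimination) installs the 1-ethoxyvinyl group, and cold dilute acid should protonate the unsubstituted CH2 terminus of the acyclic enol ether faster than the ring enol ether, which after hydrolysis is deactivated as an α-alkoxy enone.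

Step 4
Reactants: 7 1-(6,6-dimethyl-5,6-dihydro-4H-pyran-2-yl)ethan-1-one
Product: 8 1-(6,6-dimethyl-5,6-dihydro-4H-pyran-2-yl)vinyl acetate
Conditions: KN(SiMe3)2, THF, −78 °C; Ac2O, −78 → 0 °C; chromatography on Et3N-treated silica
Reagents that add atoms: acetic anhydride, CC(=O)OC(C)=O
Why: Kinetic deprotonation of the methyl group (the α′ position of the enone) by a hindered amide base gives the cross-conjugated potassium enolate, which acetic anhydride should acylate on oxygen (enolate O-acylation) to give the 2-acetoxy diene.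

Step 5
Reactants: 9 prenyl bromide (1-bromo-3-methylbut-2-ene); 10 lithium acetylide–ethylenediamine complex
Product: 11 5-methylhex-4-en-1-yne
Conditions: DMSO, 15 °C → rt; pentane extraction, distillation
Reagents that add atoms: none
Why: SN2 alkylation of lithium acetylide at the primary carbon of the allylic bromide in DMSO is the standard way to make 1,4-enynes, and the product is protected from isomerisation as its acetylide until work-up.

Step 6
Reactants: 12 2,4-dihydroxybenzaldehyde; 9 prenyl bromide
Product: 13 2-hydroxy-4-[(3-methylbut-2-en-1-yl)oxy]benzaldehyde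
Conditions: K2CO3 (1.0 equiv), acetone, rt
Reagents that add atoms: none
Why: The 4-OH is the more acidic and unchelated phenol (the 2-OH is hydrogen-bonded to the aldehyde), so one equivalent of mild base should give selective Williamson etherification at O4.

Step 7
Reactants: 13 2-hydroxy-4-[(3-methylbut-2-en-1-yl)oxy]benzaldehyde
Product: 14 2-(methoxymethoxy)-4-[(3-methylbut-2-en-1-yl)oxy]benzaldehyde
Conditions: MOMCl, i-Pr2NEt, CH2Cl2, 0 °C → rt
Reagents that add atoms: chloromethyl methyl ether, COCCl
Why: O-alkylation of the remaining phenol with the reactive α-chloro ether masks O2 as an acetal, which removes the hydrogen bond that would otherwise steer the coming rearrangement to C3.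

Step 8
Reactants: 14 2-(methoxymethoxy)-4-[(3-methylbut-2-en-1-yl)oxy]benzaldehyde
Product: 15 4-hydroxy-2-(methoxymethoxy)-5-(2-methylbut-3-en-2-yl)benzaldehyde
Conditions: EtOH/H2O (4:1), 130 °C, sealed tube
Reagents that add atoms: none
Why: Aromatic Claisen rearrangement ([3,3]-sigmatropic shift with allyl inversion, then tautomerisation) turns the prenyl ether into the ortho 1,1-dimethylallyl phenol, C5 being preferred over C3 because C3 lies between two oxygen substituents and cannot easily take up the quaternary carbon, while water lowers the temperature needed and so limits follow-up reactions.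

Step 9
Reactants: 15 4-hydroxy-2-(methoxymethoxy)-5-(2-methylbut-3-en-2-yl)benzaldehyde
Product: 16 2,4-bis(methoxymethoxy)-5-(2-methylbut-3-en-2-yl)benzaldehyde
Conditions: NaH, MOMCl, DMF, 0 °C → rt
Reagents that add atoms: chloromethyl methyl ether, COCCl
Why: The sodium phenoxide, although flanked by the tertiary alkyl group, should be alkylated cleanly by the small and reactive chloromethyl ether (Williamson-type O-alkylation).

Step 10
Reactants: 16 2,4-bis(methoxymethoxy)-5-(2-methylbut-3-en-2-yl)benzaldehyde; 17 trimethyl phosphonoacetate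
Product: 18 methyl (E)-3-[2,4-bis(methoxymethoxy)-5-(2-methylbut-3-en-2-yl)phenyl]prop-2-enoate
Conditions: NaH, THF, 0 °C → rt
Reagents that add atoms: none
Why: Horner–Wadsworth–Emmons olefination of the aryl aldehyde with the stabilised phosphonate anion should give the E-cinnamate under thermodynamic control of the oxaphosphetane pathway.

Step 11
Reactants: 18 methyl (E)-3-[2,4-bis(methoxymethoxy)-5-(2-methylbut-3-en-2-yl)phenyl]prop-2-enoate
Product: 19 methyl 3-[2,4-bis(methoxymethoxy)-5-(2-methylbut-3-en-2-yl)phenyl]propanoate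
Conditions: Mg turnings, MeOH, 0 °C → rt
Reagents that add atoms: none
Why: Dissolving-metal conjugate reduction (electron transfer from magnesium to the cinnamate, protonation by methanol) saturates only the conjugated C=C and leaves the isolated vinyl group untouched, and the methyl ester matches the solvent so that no transesterification mixture arises.

Step 12
Reactants: 19 methyl 3-[2,4-bis(methoxymethoxy)-5-(2-methylbut-3-en-2-yl)phenyl]propanoate
Product: 20 3-[2,4-bis(methoxymethoxy)-5-(2-methylbut-3-en-2-yl)phenyl]-N-methoxy-N-methylpropanamide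
Conditions: MeNH(OMe)·HCl, i-PrMgCl, THF, −20 → 0 °C
Reagents that add atoms: N,O-dimethylhydroxylamine hydrochloride, CNOC.Cl
Why: The chloromagnesium amide of N,O-dimethylhydroxylamine converts esters directly into Weinreb amides by acyl substitution, and the chelated product resists further attack.

Step 13
Reactants: 20 3-[2,4-bis(methoxymethoxy)-5-(2-methylbut-3-en-2-yl)phenyl]-N-methoxy-N-methylpropanamide; 11 5-methylhex-4-en-1-yne
Product: 21 1-[2,4-bis(methoxymethoxy)-5-(2-methylbut-3-en-2-yl)phenyl]-8-methylnon-7-en-4-yn-3-one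
Conditions: 11, n-BuLi, THF, −78 °C; then 20, −78 → −20 °C; inverse quench into cold 0.5 M HCl
Reagents that add atoms: none
Why: Weinreb ketone synthesis: the lithium acetylide adds once to give a stable chelated tetrahedral intermediate, and the cold acidic quench releases the ynone while protonating the liberated amine so that it cannot add to the ynone or isomerise its propargylic–allylic CH2.

Step 14
Reactants: 8 1-(6,6-dimethyl-5,6-dihydro-4H-pyran-2-yl)vinyl acetate; 21 1-[2,4-bis(methoxymethoxy)-5-(2-methylbut-3-en-2-yl)phenyl]-8-methylnon-7-en-4-yn-3-one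
Product: 23 6-{3-[2,4-bis(methoxymethoxy)-5-(2-methylbut-3-en-2-yl)phenyl]propanoyl}-2,2-dimethyl-5-(3-methylbut-2-en-1-yl)chroman-8-yl acetate, via dihydro cycloadduct 22 (not isolated)
Conditions: 8 (1.3 equiv), BHT (cat.), PhMe, 110 °C, sealed base-washed tube; then DDQ (in portions), PhMe, 0 °C → rt
Reagents that add atoms: none
Why: A concerted, asynchronous normal-electron-demand [4+2] cycloaddition between the electron-rich 2,3-dioxygenated diene (C7=C8–C8a=C4a) and the electron-poor triple bond of the ynone forms C4a–C5 and C6–C7 suprafacially in one event, and this intermolecular cycloaddition is the mode by which carbocyclic ring B closes. The closest known reaction type is the Diels–Alder reaction of 2-oxygenated dienes with alkynyl ketones followed by quinone dehydrogenation of the resulting cyclohexa-1,4-diene. Adduct 22 holds two doubly allylic sp3 carbons (C4a–H and C7–H2), so DDQ should take hydride from one and a proton from the other, which makes ring B aromatic and the sequence irreversible. The only new stereocentre, C4a of 22, forms racemic and disappears on aromatisation, so no stereocontrol is asked of the step. The selectivity that is needed is regiochemical: the ring enol ether oxygen on C8a is a stronger donor than the acetoxy group on C8, which places the largest HOMO coefficient on C4a, so C4a should bond to the β-carbon of the ynone (the one carrying the prenyl CH2) and the acyl group should end on C6, para to O1. Chemoselectivity in the oxidation rests on the much higher hydride-donor ability of the cyclohexadiene compared with the benzylic and allylic C–H bonds elsewhere, which is why DDQ is added cold and only until 22 is consumed.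

Step 15
Reactants: 23 6-{3-[2,4-bis(methoxymethoxy)-5-(2-methylbut-3-en-2-yl)phenyl]propanoyl}-2,2-dimethyl-5-(3-methylbut-2-en-1-yl)chroman-8-yl acetate
Product: 24 3-[2,4-bis(methoxymethoxy)-5-(2-methylbut-3-en-2-yl)phenyl]-1-[8-hydroxy-2,2-dimethyl-5-(3-methylbut-2-en-1-yl)chroman-6-yl]propan-1-one
Conditions: K2CO3 (cat.), MeOH, rt
Reagents that add atoms: none
Why: Base-mediated transesterification cleaves the activated aryl acetate under conditions that leave the ketone and the MOM ethers alone, and doing so first spares the acetate from partial acyl transfer to the hydrazide in the next step.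

Step 16
Reactants: 24 3-[2,4-bis(methoxymethoxy)-5-(2-methylbut-3-en-2-yl)phenyl]-1-[8-hydroxy-2,2-dimethyl-5-(3-methylbut-2-en-1-yl)chroman-6-yl]propan-1-one
Product: 25 N'-{3-[2,4-bis(methoxymethoxy)-5-(2-methylbut-3-en-2-yl)phenyl]-1-[8-hydroxy-2,2-dimethyl-5-(3-methylbut-2-en-1-yl)chroman-6-yl]propylidene}-4-methylbenzenesulfonohydrazide (mixture of C=N isomers)
Conditions: TsNHNH2, EtOH, 70 °C
Reagents that add atoms: 4-methylbenzenesulfonohydrazide, Cc1ccc(cc1)S(=O)(=O)NN
Why: Condensation of the aryl alkyl ketone with tosylhydrazide gives the hydrazone without added strong acid, so the MOM acetals should survive.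

Step 17
Reactants: 25 the tosylhydrazone of step 16
Product: 28 6-{3-[2,4-bis(methoxymethoxy)-5-(2-methylbut-3-en-2-yl)phenyl]propyl}-2,2-dimethyl-5-(3-methylbut-2-en-1-yl)chroman-8-ol, via N-boryl hydrazine 26 (not isolated), via alkyl diazene 27 (not isolated)
Conditions: catecholborane (excess), CHCl3, 0 °C → rt; then NaOAc·3H2O, 60 °C
Reagents that add atoms: none
Why: Catecholborane reduction of a tosylhydrazone: hydride adds to the C=N carbon, acetate then triggers loss of sulfinate to give the monoalkyl diazene, which expels N2 and leaves CH2, while uncatalysed hydroboration of the alkenes is too slow at this temperature and the phenol only consumes one equivalent of borane as a borate that is cleaved on work-up.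

Step 18
Reactants: 28 6-{3-[2,4-bis(methoxymethoxy)-5-(2-methylbut-3-en-2-yl)phenyl]propyl}-2,2-dimethyl-5-(3-methylbut-2-en-1-yl)chroman-8-ol
Product: 29 Kazinol D, 4-{3-[8-hydroxy-2,2-dimethyl-5-(3-methylbut-2-en-1-yl)chroman-6-yl]propyl}-6-(2-methylbut-3-en-2-yl)benzene-1,3-diol
Conditions: 3 M aq. HCl/MeOH, 40 °C
Reagents that add atoms: none
Why: Acid-catalysed acetal exchange with methanol removes both MOM groups, and the conditions should spare the alkenes because the prenyl group has no ortho hydroxyl to cyclise onto and the monosubstituted vinyl group is not protonated by dilute acid.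

**Compound list**

1 | ethyl 5-oxohexanoate | CCOC(=O)CCCC(C)=O | starting material
2 | ethyl 5-hydroxy-5-methylhexanoate (present as its bromomagnesium alkoxide) | CCOC(=O)CCCC(C)(C)O | intermediate (not isolated)
3 | 6,6-dimethyltetrahydro-2H-pyran-2-one | CC1(C)CCCC(=O)O1 | intermediate
4 | 6,6-dimethyl-5,6-dihydro-4H-pyran-2-yl diphenyl phosphate | CC1(C)CCC=C(OP(=O)(Oc2ccccc2)Oc2ccccc2)O1 | intermediate
5 | tributyl(1-ethoxyvinyl)stannane | CCCC[Sn](CCCC)(CCCC)C(=C)OCC | starting material
6 | 2-(1-ethoxyethenyl)-6,6-dimethyl-5,6-dihydro-4H-pyran | C=C(OCC)C1=CCCC(C)(C)O1 | intermediate (not isolated)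
7 | 1-(6,6-dimethyl-5,6-dihydro-4H-pyran-2-yl)ethan-1-one | CC(=O)C1=CCCC(C)(C)O1 | intermediate
8 | 1-(6,6-dimethyl-5,6-dihydro-4H-pyran-2-yl)vinyl acetate | C=C(OC(C)=O)C1=CCCC(C)(C)O1 | intermediate
9 | prenyl bromide (1-bromo-3-methylbut-2-ene) | CC(C)=CCBr | starting material
10 | lithium acetylide–ethylenediamine complex | [Li+].[C-]#C.NCCN | starting material
11 | 5-methylhex-4-en-1-yne | C#CCC=C(C)C | intermediate
12 | 2,4-dihydroxybenzaldehyde | O=Cc1ccc(O)cc1O | starting material
13 | 2-hydroxy-4-[(3-methylbut-2-en-1-yl)oxy]benzaldehyde | CC(C)=CCOc1ccc(C=O)c(O)c1 | intermediate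
14 | 2-(methoxymethoxy)-4-[(3-methylbut-2-en-1-yl)oxy]benzaldehyde | COCOc1cc(OCC=C(C)C)ccc1C=O | intermediate
15 | 4-hydroxy-2-(methoxymethoxy)-5-(2-methylbut-3-en-2-yl)benzaldehyde | C=CC(C)(C)c1cc(C=O)c(OCOC)cc1O | intermediate
16 | 2,4-bis(methoxymethoxy)-5-(2-methylbut-3-en-2-yl)benzaldehyde | C=CC(C)(C)c1cc(C=O)c(OCOC)cc1OCOC | intermediate
17 | trimethyl phosphonoacetate | COC(=O)CP(=O)(OC)OC | starting material
18 | methyl (E)-3-[2,4-bis(methoxymethoxy)-5-(2-methylbut-3-en-2-yl)phenyl]prop-2-enoate | C=CC(C)(C)c1cc(/C=C/C(=O)OC)c(OCOC)cc1OCOC | intermediate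
19 | methyl 3-[2,4-bis(methoxymethoxy)-5-(2-methylbut-3-en-2-yl)phenyl]propanoate | C=CC(C)(C)c1cc(CCC(=O)OC)c(OCOC)cc1OCOC | intermediate
20 | 3-[2,4-bis(methoxymethoxy)-5-(2-methylbut-3-en-2-yl)phenyl]-N-methoxy-N-methylpropanamide | C=CC(C)(C)c1cc(CCC(=O)N(C)OC)c(OCOC)cc1OCOC | intermediate
21 | 1-[2,4-bis(methoxymethoxy)-5-(2-methylbut-3-en-2-yl)phenyl]-8-methylnon-7-en-4-yn-3-one | C=CC(C)(C)c1cc(CCC(=O)C#CCC=C(C)C)c(OCOC)cc1OCOC | intermediate
22 | 6-{3-[2,4-bis(methoxymethoxy)-5-(2-methylbut-3-en-2-yl)phenyl]propanoyl}-2,2-dimethyl-5-(3-methylbut-2-en-1-yl)-3,4,4a,7-tetrahydro-2H-chromen-8-yl acetate (racemic at C4a) | C=CC(C)(C)c1cc(CCC(=O)C2=C(CC=C(C)C)C3CCC(C)(C)OC3=C(OC(C)=O)C2)c(OCOC)cc1OCOC | intermediate (not isolated)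
23 | 6-{3-[2,4-bis(methoxymethoxy)-5-(2-methylbut-3-en-2-yl)phenyl]propanoyl}-2,2-dimethyl-5-(3-methylbut-2-en-1-yl)chroman-8-yl acetate | C=CC(C)(C)c1cc(CCC(=O)c2cc(OC(C)=O)c3c(c2CC=C(C)C)CCC(C)(C)O3)c(OCOC)cc1OCOC | intermediate
24 | 3-[2,4-bis(methoxymethoxy)-5-(2-methylbut-3-en-2-yl)phenyl]-1-[8-hydroxy-2,2-dimethyl-5-(3-methylbut-2-en-1-yl)chroman-6-yl]propan-1-one | C=CC(C)(C)c1cc(CCC(=O)c2cc(O)c3c(c2CC=C(C)C)CCC(C)(C)O3)c(OCOC)cc1OCOC | intermediate
25 | N'-{3-[2,4-bis(methoxymethoxy)-5-(2-methylbut-3-en-2-yl)phenyl]-1-[8-hydroxy-2,2-dimethyl-5-(3-methylbut-2-en-1-yl)chroman-6-yl]propylidene}-4-methylbenzenesulfonohydrazide (C=N isomer mixture) | C=CC(C)(C)c1cc(CCC(=NNS(=O)(=O)c2ccc(C)cc2)c2cc(O)c3c(c2CC=C(C)C)CCC(C)(C)O3)c(OCOC)cc1OCOC | intermediate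
26 | N'-(1,3,2-benzodioxaborol-2-yl)-N'-{3-[2,4-bis(methoxymethoxy)-5-(2-methylbut-3-en-2-yl)phenyl]-1-[8-hydroxy-2,2-dimethyl-5-(3-methylbut-2-en-1-yl)chroman-6-yl]propyl}-4-methylbenzenesulfonohydrazide (racemic) | C=CC(C)(C)c1cc(CCC(N(B2Oc3ccccc3O2)NS(=O)(=O)c2ccc(C)cc2)c2cc(O)c3c(c2CC=C(C)C)CCC(C)(C)O3)c(OCOC)cc1OCOC | intermediate (not isolated)
27 | {3-[2,4-bis(methoxymethoxy)-5-(2-methylbut-3-en-2-yl)phenyl]-1-[8-hydroxy-2,2-dimethyl-5-(3-methylbut-2-en-1-yl)chroman-6-yl]propyl}diazene (racemic) | C=CC(C)(C)c1cc(CCC(N=N)c2cc(O)c3c(c2CC=C(C)C)CCC(C)(C)O3)c(OCOC)cc1OCOC | intermediate (not isolated)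
28 | 6-{3-[2,4-bis(methoxymethoxy)-5-(2-methylbut-3-en-2-yl)phenyl]propyl}-2,2-dimethyl-5-(3-methylbut-2-en-1-yl)chroman-8-ol | C=CC(C)(C)c1cc(CCCc2cc(O)c3c(c2CC=C(C)C)CCC(C)(C)O3)c(OCOC)cc1OCOC | intermediate
29 | Kazinol D | C=CC(C)(C)c1cc(CCCc2cc(O)c3c(c2CC=C(C)C)CCC(C)(C)O3)c(O)cc1O | target

**Step count**

Total: 18 steps. Longest linear sequence: 13 steps (steps 6–18, from 2,4-dihydroxybenzaldehyde).

**The three steps most likely to fail**

1. Step 14 (cycloaddition and dehydrogenation). The cycloaddition may be slower than isomerisation of the propargylic–allylic CH2 of 21 to the allenyl ketone or than oligomerisation of the electron-rich diene. Regiocontrol may erode if the two bonds form more synchronously than expected. DDQ may go on to abstract benzylic or allylic hydride once the cyclohexadiene is used up. The fallback keeps the same ring construction but moves the union with ring A to a later aldol step, so the valuable ring A fragment is not exposed to the hot cycloaddition and the dienophile can be used in excess. It sets out from enyne 11 (with diene 8 and aldehyde 16) and comes back at hydroxy ketone 24. The lithium acetylide of 11 (n-BuLi, THF, −78 °C) would be acylated with N-methoxy-N-methylacetamide to give 7-methyloct-6-en-3-yn-2-one F1. Heating excess F1 with 8 would give 6-acetyl-2,2-dimethyl-5-(3-methylbut-2-en-1-yl)-3,4,4a,7-tetrahydro-2H-chromen-8-yl acetate F2, and DDQ would aromatise it without isolation to 6-acetyl-2,2-dimethyl-5-(3-methylbut-2-en-1-yl)chroman-8-yl acetate F3. Claisen–Schmidt condensation of F3 with 16 (KOH, EtOH/H2O, rt), in which the aryl acetate is hydrolysed as well, would give (E)-3-[2,4-bis(methoxymethoxy)-5-(2-methylbut-3-en-2-yl)phenyl]-1-[8-hydroxy-2,2-dimethyl-5-(3-methylbut-2-en-1-yl)chroman-6-yl]prop-2-en-1-one F4. Conjugate reduction of the enone with [(Ph3P)CuH]6 in benzene (in excess, to allow for the phenol) would then give 24.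

2. Step 8 (aromatic Claisen rearrangement). The allyl group may migrate partly to C3, the ortho 1,1-dimethylallyl phenol may rearrange further (abnormal Claisen) or cyclise, and the prenyl ether may simply be cleaved at the temperature needed. The fallback replaces the sigmatropic shift by a cross-coupling; it sets out from 2,4-dihydroxybenzaldehyde 12 and comes back at cinnamate 18. Bromination of 12 (Br2, AcOH, rt) would give 5-bromo-2,4-dihydroxybenzaldehyde F5. Double MOM protection (NaH, MOMCl, DMF) would give 5-bromo-2,4-bis(methoxymethoxy)benzaldehyde F6. Horner–Wadsworth–Emmons olefination with 17 (NaH, THF) would give methyl (E)-3-[5-bromo-2,4-bis(methoxymethoxy)phenyl]prop-2-enoate F7; the aldehyde is removed at this point so that it cannot be allylated by the boron reagent. A ligand-controlled, branch-selective (γ-selective) Suzuki–Miyaura coupling of F7 with pinacol (3-methylbut-2-en-1-yl)boronate (Pd(OAc)2, 1,1'-bis(di-tert-butylphosphino)ferrocene, K3PO4, THF/H2O, 60 °C) would deliver the 1,1-dimethylallyl group and give 18.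

3. Step 17 (deoxygenation through the tosylhydrazone). Hydride transfer to the hindered, ortho-substituted hydrazone may be incomplete. The diazene may break down by a radical path that lets the benzylic radical add to the neighbouring prenyl double bond. Base-induced elimination of the hydrazone to a styrene may also compete. The fallback uses a dissolving-metal deoxygenation; it sets out from hydroxy ketone 24 and comes back at the target 29. The phenol of 24 would first be protected (NaH, MOMCl, DMF), because a phenoxide on ring B would block electron uptake, giving 3-[2,4-bis(methoxymethoxy)-5-(2-methylbut-3-en-2-yl)phenyl]-1-[8-(methoxymethoxy)-2,2-dimethyl-5-(3-methylbut-2-en-1-yl)chroman-6-yl]propan-1-one F8. Treatment with Li in NH3/THF at −78 °C and then NH4Cl (reduction of the aryl ketone to the benzylic alkoxide and hydrogenolysis of the benzylic C–O bond on protonation) would give 6-{3-[2,4-bis(methoxymethoxy)-5-(2-methylbut-3-en-2-yl)phenyl]propyl}-8-(methoxymethoxy)-2,2-dimethyl-5-(3-methylbut-2-en-1-yl)chromane F9. The conditions of step 18 (3 M aq. HCl/MeOH, 40 °C) would then remove all three MOM groups and give 29.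

**Further compounds**

F1 | step 14 | 7-methyloct-6-en-3-yn-2-one | CC(=O)C#CCC=C(C)C
F2 | step 14 | 6-acetyl-2,2-dimethyl-5-(3-methylbut-2-en-1-yl)-3,4,4a,7-tetrahydro-2H-chromen-8-yl acetate (racemic) | CC(=O)C1=C(CC=C(C)C)C2CCC(C)(C)OC2=C(OC(C)=O)C1
F3 | step 14 | 6-acetyl-2,2-dimethyl-5-(3-methylbut-2-en-1-yl)chroman-8-yl acetate | CC(=O)Oc1cc(C(C)=O)c(CC=C(C)C)c2c1OC(C)(C)CC2
F4 | step 14 | (E)-3-[2,4-bis(methoxymethoxy)-5-(2-methylbut-3-en-2-yl)phenyl]-1-[8-hydroxy-2,2-dimethyl-5-(3-methylbut-2-en-1-yl)chroman-6-yl]prop-2-en-1-one | C=CC(C)(C)c1cc(/C=C/C(=O)c2cc(O)c3c(c2CC=C(C)C)CCC(C)(C)O3)c(OCOC)cc1OCOC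
F5 | step 8 | 5-bromo-2,4-dihydroxybenzaldehyde | O=Cc1cc(Br)c(O)cc1O
F6 | step 8 | 5-bromo-2,4-bis(methoxymethoxy)benzaldehyde | COCOc1cc(OCOC)c(C=O)cc1Br
F7 | step 8 | methyl (E)-3-[5-bromo-2,4-bis(methoxymethoxy)phenyl]prop-2-enoate | COCOc1cc(OCOC)c(/C=C/C(=O)OC)cc1Br
F8 | step 17 | 3-[2,4-bis(methoxymethoxy)-5-(2-methylbut-3-en-2-yl)phenyl]-1-[8-(methoxymethoxy)-2,2-dimethyl-5-(3-methylbut-2-en-1-yl)chroman-6-yl]propan-1-one | C=CC(C)(C)c1cc(CCC(=O)c2cc(OCOC)c3c(c2CC=C(C)C)CCC(C)(C)O3)c(OCOC)cc1OCOC
F9 | step 17 | 6-{3-[2,4-bis(methoxymethoxy)-5-(2-methylbut-3-en-2-yl)phenyl]propyl}-8-(methoxymethoxy)-2,2-dimethyl-5-(3-methylbut-2-en-1-yl)chromane | C=CC(C)(C)c1cc(CCCc2cc(OCOC)c3c(c2CC=C(C)C)CCC(C)(C)O3)c(OCOC)cc1OCOC
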